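**Strategy.** The target is cut at both sp2–sp3 bonds of its only stereocentre. This methine joins C3 of the acetyl-bearing chromene (rings A/B) to C6' of the dimethoxychromene (rings C/D) and otherwise carries only H and CH3, so its CH–CH3 unit is ethylene. One enantioselective palladium-catalysed three-component coupling of a chromen-3-yl triflate, ethylene and a chromen-6-ylboronic acid should forge both bonds and the (S) stereocentre. The triflate comes from a 2,2-dimethylchroman-3-one whose quaternary C2 permits enolisation only toward C4; its chelated 5-OH is masked as an acetate. The boronic acid is made by bromine–lithium exchange, so that boron sits unambiguously between the two methoxy groups.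

Key step: step 7

Assumption: 4-bromo-3,5-dimethoxyphenol (9) is taken as a catalogue compound.
Assumption: the sense of induction of the pyridine–oxazoline ligand on this allyl system cannot be predicted; whichever ligand enantiomer delivers the (S)-product would be used, as judged from a first run.

**Step 1**
Reactants: 1 2',4'-dihydroxy-6'-methoxyacetophenone; 2 3-methylbut-2-enal (prenal)
Product: 4 1-(5-hydroxy-7-methoxy-2,2-dimethyl-2H-chromen-6-yl)ethan-1-one, via ortho-quinone methide 3 (not isolated)
Conditions: 2 (2 equiv), pyridine, 120 °C, sealed vessel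
Reagents that add atoms: none
Why: Pyridine-mediated chromenylation of a mono-chelated resorcinol (Knoevenagel-type C-alkenylation, then oxa-6π electrocyclisation): the acetyl–2'-OH hydrogen bond fixes enol character in C3'=C4', so C3' between the two hydroxyls should attack prenal and dienone 3 should close through the 4'-oxygen, leaving the chelated 2'-OH as the future 5-OH.

**Step 2**
Reactants: 4 1-(5-hydroxy-7-methoxy-2,2-dimethyl-2H-chromen-6-yl)ethan-1-one
Product: 5 6-acetyl-7-methoxy-2,2-dimethyl-2H-chromen-5-yl acetate
Conditions: Ac2O, pyridine, DMAP (cat.), CH2Cl2, rt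
Reagents that add atoms: acetic anhydride, CC(=O)OC(C)=O
Why: DMAP-catalysed O-acylation should overcome the hydrogen bond of the chelated phenol; the acetate keeps the phenol out of the later triflation and tempers the arene for the oxidation that follows.

**Step 3**
Reactants: 5 6-acetyl-7-methoxy-2,2-dimethyl-2H-chromen-5-yl acetate
Product: 7 6-acetyl-7-methoxy-2,2-dimethyl-3-oxo-3,4-dihydro-2H-chromen-5-yl acetate, via racemic 3,4-epoxide 6 (not isolated)
Conditions: DMDO (1.1 equiv), acetone, 0 °C; evaporate; ZnI2 (10 mol %), toluene, rt
Reagents that add atoms: dimethyldioxirane, CC1(C)OO1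
Why: Neutral epoxidation of the electron-rich C3=C4 styrene bond followed by Meinwald rearrangement: the Lewis acid should open the benzylic C4–O bond (cation stabilised by O1 and 7-OMe) and a 1,2-hydride shift from C3 should give the C3 ketone, as in the conversion of dihydronaphthalene oxides into 2-tetralones.

**Step 4**
Reactants: 7 6-acetyl-7-methoxy-2,2-dimethyl-3-oxo-3,4-dihydro-2H-chromen-5-yl acetate
Product: 8 6-acetyl-7-methoxy-2,2-dimethyl-3-{[(trifluoromethyl)sulfonyl]oxy}-2H-chromen-5-yl acetate
Conditions: Tf2O (1.2 equiv), 2,6-di-tert-butyl-4-methylpyridine (1.5 equiv), CH2Cl2, −78 to 0 °C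
Reagents that add atoms: trifluoromethanesulfonic anhydride, O=S(=O)(OS(=O)(=O)C(F)(F)F)C(F)(F)F
Why: Enol triflation under non-enolate conditions: C2 is quaternary, so only the acidic benzylic C4–H can be lost and a single C3=C4 triflate should form, while the doubly ortho-substituted aryl methyl ketone and the aryl acetate, which a metal enolate could engage, should stay untouched.

**Step 5**
Reactants: 9 4-bromo-3,5-dimethoxyphenol; 2 3-methylbut-2-enal (prenal)
Product: 11 6-bromo-5,7-dimethoxy-2,2-dimethyl-2H-chromene, via ortho-quinone methide 10 (not isolated)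
Conditions: 2 (1.5 equiv), ethylenediammonium diacetate (10 mol %), xylene, reflux
Reagents that add atoms: none
Why: Amine-salt-catalysed chromenylation (Knoevenagel-type condensation, then oxa-6π electrocyclisation) of an electron-rich phenol; phenol 9 is symmetric, so both ortho carbons are equivalent, the para position is blocked, and only one chromene can form, with bromine fixed between the two methoxy groups.

**Step 6**
Reactants: 11 6-bromo-5,7-dimethoxy-2,2-dimethyl-2H-chromene
Product: 14 (5,7-dimethoxy-2,2-dimethyl-2H-chromen-6-yl)boronic acid, via aryllithium 12 (not isolated), via lithium aryltriisopropoxyborate 13 (not isolated)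
Conditions: n-BuLi (1.05 equiv), THF, −78 °C; B(OiPr)3, −78 °C to rt; 1 M HCl, 0 °C, brief
Reagents that add atoms: triisopropyl borate, CC(C)OB(OC(C)C)OC(C)C; water, O
Why: Bromine–lithium exchange is faster than any ring deprotonation and places lithium exactly at C6 (a deprotonative lithiation could not reliably tell C6 from C8), and borate trapping with cold dilute-acid hydrolysis is the standard route to 2,6-dimethoxyarylboronic acids.

**Step 7**
Reactants: 8 6-acetyl-7-methoxy-2,2-dimethyl-3-{[(trifluoromethyl)sulfonyl]oxy}-2H-chromen-5-yl acetate; 15 ethylene; 14 (5,7-dimethoxy-2,2-dimethyl-2H-chromen-6-yl)boronic acid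
Product: 16 6-acetyl-3-[(1S)-1-(5,7-dimethoxy-2,2-dimethyl-2H-chromen-6-yl)ethyl]-7-methoxy-2,2-dimethyl-2H-chromen-5-yl acetate
Conditions: Pd2(dba)3·CHCl3 (5 mol %), 4-tert-butyl-2-[5-(trifluoromethyl)pyridin-2-yl]-4,5-dihydrooxazole (12 mol %, of the handedness that delivers 16), 14 (2 equiv), NaHCO3 (2 equiv), ethylene (1 atm), degassed DMA, 45 °C
Reagents that add atoms: none
Why: Proposed new method: zerovalent palladium should insert into the C3–O bond of triflate 8, the cationic alkenylpalladium should carbopalladate ethylene, and β-hydride elimination with reinsertion in the opposite sense should move the metal to the carbon next to C3, giving a π-allyl over CH(CH3)–C3–C4 that is arylated at its CH(CH3) end by transmetalation from 14 and inner-sphere reductive elimination. The closest known reaction is the ligand-free racemic 1,1-alkenylarylation of ethylene with alkenyl triflates and arylboronic acids; keeping a chiral pyridine–oxazoline on palladium through β-hydride elimination and reinsertion is borrowed from enantioselective relay Heck reactions of alkenyl triflates, but ligand control in the ethylene coupling itself is without precedent. No ring is closed. The stereocentre is fixed when the ligated palladium hydride returns to one enantiotopic face of the bound vinyl group; interconversion of the allyl isomers through the CH(CH3)-bound σ-form and the stereoretentive reductive elimination leave that carbon untouched, so the ligand is the controlling element. The step needs C–C formation at CH(CH3) and not at C4, which the retained C3=C4 styrene conjugation and the shielding peri 5-acetoxy group should secure. It also needs ethylene insertion to outpace direct Suzuki–Miyaura coupling, which the slow transmetalation of the di-ortho-methoxy boronic acid, the ethylene atmosphere and the mild base NaHCO3 (which also spares the acetate and limits protodeboronation) should provide.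

**Step 8**
Reactants: 16 6-acetyl-3-[(1S)-1-(5,7-dimethoxy-2,2-dimethyl-2H-chromen-6-yl)ethyl]-7-methoxy-2,2-dimethyl-2H-chromen-5-yl acetate
Product: 17 1-{3-[(1S)-1-(5,7-dimethoxy-2,2-dimethyl-2H-chromen-6-yl)ethyl]-5-hydroxy-7-methoxy-2,2-dimethyl-2H-chromen-6-yl}ethan-1-one
Conditions: K2CO3 (cat.), MeOH, rt; aq. NH4Cl
Reagents that add atoms: none
Why: Base-catalysed transesterification (methanolysis) of the activated aryl acetate should free the chelated phenol; carbonate in methanol cannot deprotonate the doubly allylic–benzylic methine, so the (S) centre is not at risk.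

**Compound list**
1 | 2',4'-dihydroxy-6'-methoxyacetophenone | CC(=O)c1c(O)cc(O)cc1OC | starting material
2 | 3-methylbut-2-enal (prenal) | CC(C)=CC=O | starting material
3 | 4-acetyl-5-hydroxy-3-methoxy-6-(3-methylbut-2-en-1-ylidene)cyclohexa-2,4-dien-1-one (ortho-quinone methide, alkene geometry undefined) | CC(=O)C1=C(O)C(=CC=C(C)C)C(=O)C=C1OC | intermediate (not isolated)
4 | 1-(5-hydroxy-7-methoxy-2,2-dimethyl-2H-chromen-6-yl)ethan-1-one | COc1cc2c(c(O)c1C(C)=O)C=CC(C)(C)O2 | intermediate
5 | 6-acetyl-7-methoxy-2,2-dimethyl-2H-chromen-5-yl acetate | COc1cc2c(c(OC(C)=O)c1C(C)=O)C=CC(C)(C)O2 | intermediate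
6 | racemic 6-acetyl-3,4-epoxy-7-methoxy-2,2-dimethylchroman-5-yl acetate | COc1cc2c(c(OC(C)=O)c1C(C)=O)C3OC3C(C)(C)O2 | intermediate (not isolated)
7 | 6-acetyl-7-methoxy-2,2-dimethyl-3-oxo-3,4-dihydro-2H-chromen-5-yl acetate | COc1cc2c(c(OC(C)=O)c1C(C)=O)CC(=O)C(C)(C)O2 | intermediate
8 | 6-acetyl-7-methoxy-2,2-dimethyl-3-{[(trifluoromethyl)sulfonyl]oxy}-2H-chromen-5-yl acetate | COc1cc2c(c(OC(C)=O)c1C(C)=O)C=C(OS(=O)(=O)C(F)(F)F)C(C)(C)O2 | intermediate
9 | 4-bromo-3,5-dimethoxyphenol | COc1cc(O)cc(OC)c1Br | starting material
10 | 4-bromo-3,5-dimethoxy-6-(3-methylbut-2-en-1-ylidene)cyclohexa-2,4-dien-1-one (ortho-quinone methide, alkene geometry undefined) | COC1=CC(=O)C(=CC=C(C)C)C(OC)=C1Br | intermediate (not isolated)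
11 | 6-bromo-5,7-dimethoxy-2,2-dimethyl-2H-chromene | COc1cc2c(c(OC)c1Br)C=CC(C)(C)O2 | intermediate
12 | (5,7-dimethoxy-2,2-dimethyl-2H-chromen-6-yl)lithium | [Li]c1c(OC)cc2c(c1OC)C=CC(C)(C)O2 | intermediate (not isolated)
13 | lithium (5,7-dimethoxy-2,2-dimethyl-2H-chromen-6-yl)tri(propan-2-yloxy)borate | [Li+].CC(C)O[B-](OC(C)C)(OC(C)C)c1c(OC)cc2c(c1OC)C=CC(C)(C)O2 | intermediate (not isolated)
14 | (5,7-dimethoxy-2,2-dimethyl-2H-chromen-6-yl)boronic acid | OB(O)c1c(OC)cc2c(c1OC)C=CC(C)(C)O2 | intermediate
15 | ethylene | C=C | starting material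
16 | 6-acetyl-3-[(1S)-1-(5,7-dimethoxy-2,2-dimethyl-2H-chromen-6-yl)ethyl]-7-methoxy-2,2-dimethyl-2H-chromen-5-yl acetate | COc1cc2c(c(OC(C)=O)c1C(C)=O)C=C([C@H](C)c1c(OC)cc3c(c1OC)C=CC(C)(C)O3)C(C)(C)O2 | intermediate
17 | 1-{3-[(1S)-1-(5,7-dimethoxy-2,2-dimethyl-2H-chromen-6-yl)ethyl]-5-hydroxy-7-methoxy-2,2-dimethyl-2H-chromen-6-yl}ethan-1-one | COc1cc2c(c(O)c1C(C)=O)C=C([C@H](C)c1c(OC)cc3c(c1OC)C=CC(C)(C)O3)C(C)(C)O2 | target

**Step count.** Total: 8 steps. Longest linear sequence: 6 steps (1, 2, 3, 4, 7, 8); the boronic acid branch (5, 6) joins at step 7.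

**Steps most likely to fail**

First, step 7. The ligand may discriminate poorly between the two faces of the bound vinyl group when the hydride returns. The bidentate ligand may slow transmetalation of the hindered boronic acid until protodeboronation or diene release takes over. Aryl transfer may also leak to C4. The fallback gives up catalyst control and uses known chemistry. It sets out from 8, 15 and 14 under the established ligand-free conditions (Pd2(dba)3, NaHCO3, DMA, ethylene 1 atm, 55 °C, boronic acid in excess), which should give the racemic 5-O-acetate F1. Preparative chiral supercritical-fluid chromatography on a polysaccharide phase should then separate 16 from the (R)-enantiomer F2, and the route is rejoined at 16. The absolute configuration would be assigned by chiroptical comparison or anomalous-dispersion crystallography.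

Second, step 3. The benzylic C4 cation may be diverted before the hydride shift, by capture through the peri acetate carbonyl, by ring contraction through migration of C2, or by hydrolytic opening to a diol. The fallback avoids the cation altogether. It sets out from 5, which is epoxidised with DMDO as before to 6. The benzylic C4–O bond of 6 is then cleaved by hydrogenolysis (H2 1 atm, palladium on carbon, EtOAc, trace Et3N, rt) to give racemic 6-acetyl-3-hydroxy-7-methoxy-2,2-dimethyl-3,4-dihydro-2H-chromen-5-yl acetate F3. Oxidation of this alcohol with Dess–Martin periodinane (NaHCO3, CH2Cl2, rt) should return the route to 7.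

Third, step 1. Condensation may compete at C5', closure may occur through the chelated oxygen, and prenal may oligomerise, which would erode regiochemical purity and throughput. The fallback forms the C–C bond intramolecularly and sets out from 1. Selective O-alkylation of the non-chelated 4'-OH with 3-chloro-3-methylbut-1-yne (K2CO3, KI, acetone, reflux) should give 1-[2-hydroxy-6-methoxy-4-(2-methylbut-3-yn-2-yloxy)phenyl]ethan-1-one F4. Heating in N,N-diethylaniline (about 180 °C) should trigger an aromatic propargyl Claisen rearrangement to C3', directed by the chelate-induced bond fixation, giving 1-[2,4-dihydroxy-6-methoxy-3-(3-methylbuta-1,2-dien-1-yl)phenyl]ethan-1-one F5. A [1,5]-hydrogen shift then leads to dienone 3, and oxa-6π closure rejoins the route at 4.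

**Further compounds**
F1 | step 7 | racemic 6-acetyl-3-[1-(5,7-dimethoxy-2,2-dimethyl-2H-chromen-6-yl)ethyl]-7-methoxy-2,2-dimethyl-2H-chromen-5-yl acetate | COc1cc2c(c(OC(C)=O)c1C(C)=O)C=C(C(C)c1c(OC)cc3c(c1OC)C=CC(C)(C)O3)C(C)(C)O2
F2 | step 7 | 6-acetyl-3-[(1R)-1-(5,7-dimethoxy-2,2-dimethyl-2H-chromen-6-yl)ethyl]-7-methoxy-2,2-dimethyl-2H-chromen-5-yl acetate | COc1cc2c(c(OC(C)=O)c1C(C)=O)C=C([C@@H](C)c1c(OC)cc3c(c1OC)C=CC(C)(C)O3)C(C)(C)O2
F3 | step 3 | racemic 6-acetyl-3-hydroxy-7-methoxy-2,2-dimethyl-3,4-dihydro-2H-chromen-5-yl acetate | COc1cc2c(c(OC(C)=O)c1C(C)=O)CC(O)C(C)(C)O2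
F4 | step 1 | 1-[2-hydroxy-6-methoxy-4-(2-methylbut-3-yn-2-yloxy)phenyl]ethan-1-one | CC(=O)c1c(O)cc(OC(C)(C)C#C)cc1OC
F5 | step 1 | 1-[2,4-dihydroxy-6-methoxy-3-(3-methylbuta-1,2-dien-1-yl)phenyl]ethan-1-one | CC(=O)c1c(O)c(C=C=C(C)C)c(O)cc1OC
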